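1. Read every flask at 2.0 h, and before reckoning anything set down what stands and what is asked.

| flask | starting material | reagent | remark | time |
|---|---|---|---|---|
| autumn | 0.050 M | 1.3 equiv | run made earlier |  |
| dawn | 0.050 M | 2.6 equiv | run made earlier |  |
| south-west | 0.050 M | 1.30 equiv | everything together at the start | 2.0 h |
| south | 0.050 M (fed, over 80 min) | 1.30 equiv | all else is in the flask from the start; the feed brings no volume worth counting | 2.0 h |
| north-east | 0.050 M | 1.30 equiv (in portions, 4, over 80 min) | first portion at the start, last at 80 min | 2.0 h |
| north | 0.050 M | 1.30 equiv (fed, over 80 min) | all else is in the flask from the start; the feed brings no volume worth counting | 2.0 h |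
| north-west | 0.050 M (fed, over 20 min) | 1.30 equiv | all else is in the flask from the start; the feed brings no volume worth counting | 2.0 h |

| autumn: time / min | autumn: product / % | dawn: time / min | dawn: product / % |
|---|---|---|---|
| 10.0 | 0.6 | 1.00 | 0.1 |
| 15.0 | 1.0 | 1.33 | 0 |
| 20.0 | 1.9 | 2.00 | 0 |
| 30.0 | 3.0 | 3.00 | 0 |
| 50.0 | 6.4 | 5.00 | 0 |
| 80.0 | 10.2 | 8.00 | 0.7 |
| 120 | 15.1 | 12.0 | 1.5 |

(readings scatter by 0.3 percentage points)



1. the best flask by amount of product, in percent of the starting material charged; "all alike" if 1.5 percentage points covers them all (south-west / south / north-east / north / north-west / all alike)
2. amount of product at the end, in percent of the starting material charged, south-west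
3. amount of product at the end, in percent of the starting material charged, south
4. amount of product at the end, in percent of the starting material charged, north-east
5. amount of product at the end, in percent of the starting material charged, north
6. amount of product at the end, in percent of the starting material charged, north-west

2. Draw the autumn curve first, from its flat foot, where it stands at 0.6 % after 10.0 min, to its straight part, and take from 30.0 min to 120 min the slope s = 0.00134 min⁻¹, the supply rate: the share of the charge arriving as product per minute on the straight part of the autumn curve.

3. Run that line back to zero for the knee, the induction period, at t_L = 7.69 min, and note that the readings show no level, since the curve is still climbing at 15.1 % after 120 min.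

4. Hold the dawn run against s: with twice the reagent, its last interval climbs at 1.49 times s, a coarse reading, since a scatter of 0.3 percentage points per point lies on a rise of 0.8 points.

5. Take the slope as following the reagent in the flask, which is my own assumption, and draw north: the slope grows steadily up to a second knee at 80 min, where it reaches s, then holds, so the line ends at 9.72 %.

6. Set the forecast beside this: it names south-west as best, with 15.1 % there, 10.2 % in south, 10.3 % in north-east, 10.3 % in north and 13.9 % in north-west, holding that “the rate is first order in reagent”; its north lies above my 9.72 %.

7. Now take the scheme and what the flasks give.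

    reagent + intermediate B ⇌ product (K = 660 M⁻¹, k = 8.90 M⁻¹ min⁻¹)
    intermediate A → intermediate B (k = 0.00750 min⁻¹)
    starting material + reagent ⇌ intermediate A (K = 530 M⁻¹, k = 0.540 M⁻¹ min⁻¹)
    2 starting material → homo dimer (k = 1.80 M⁻¹ min⁻¹)
    intermediate B ⇌ intermediate C (K = 0.940, k = 0.0470 min⁻¹)

The best flask is north-west at 16.7 %, ahead of south-west at 15.2 %, south at 15.1 % and north-east at 6.30 %, while north ends at 4.54 %, below my 9.72 %. At 2.00 h, homo dimer holds 87.2 % of the charge in north, against 67.4 % in south-west. Measure the late climbs against the supply rate: north, from 80 min to 2.0 h, climbs at 0.401 times that rate, and north-west, read on from 2.00 h to 3.00 h, climbs at 0.788 times that rate, reaching 23.1 %.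

The readings come from a simulation for substances that don't exist.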